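**Retrosynthetic overview**
1. Target 7 is cut at C1–C2 and at the acyl C–O bond in one operation: a three-component isomerising hydroalkoxycarbonylation of an internal C27 alkene (5) with CO and 2-phenylethanol (6). No acid-plus-alcohol esterification is used.
2. Alkene 5, (Z)-heptacos-13-ene, comes from a C13 + C14 Wittig olefination. The position and geometry of its C=C are irrelevant because the palladium hydride catalyst walks the double bond to the chain end.
3. Phosphonium salt 2 comes from 1-bromotridecane (1) and PPh3.
4. No ring is formed: the only ring (phenyl) is bought inside 6, and the target has no stereocentre.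

Assumption: the target has no stereocentre and no stereogenic double bond, so "the single enantiomer given" is simply the one achiral compound drawn.

**Step 1**
Reactants: 1 1-bromotridecane
Product: 2 tridecyl(triphenyl)phosphonium bromide
Conditions: PPh3 (1.1 equiv), MeCN, reflux, 48 h; triturate with Et2O, dry in vacuo over P2O5
Reagents that add atoms: triphenylphosphine, c1ccc(cc1)P(c1ccccc1)c1ccccc1
Why: SN2 quaternisation of a phosphine by an unhindered primary bromide is an addition in which every atom of both partners ends up in the salt, and no stereocentre is involved.

**Step 2**
Reactants: 2 tridecyl(triphenyl)phosphonium bromide; 3 tetradecanal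
Product: 5 (Z)-heptacos-13-ene, via tridecylidene(triphenyl)phosphorane 4 (not isolated)
Conditions: NaN(SiMe3)2 (1.05 equiv), THF, 0 °C, 30 min; then 3, −78 °C to rt; hexane, filter through SiO2
Reagents that add atoms: none
Why: Wittig olefination with a non-stabilised ylide under lithium-free, kinetically controlled conditions joins the C13 and C14 pieces and gives mainly the Z alkene; the few percent of E isomer is carried along because step 3 erases the double bond, and no stereocentre is created.

**Step 3**
Reactants: 5 (Z)-heptacos-13-ene; 6 2-phenylethanol
Product: 7 2-phenylethyl octacosanoate
Conditions: Pd(OAc)2 (1 mol %), 1,2-bis(di-tert-butylphosphinomethyl)benzene (5 mol %), MeSO3H (10 mol %), CO (20 bar), 6 (5 equiv), toluene, 90 °C, 72 h; recrystallise from acetone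
Reagents that add atoms: carbon monoxide, [C-]#[O+]
Why: Isomerising hydroalkoxycarbonylation, in which the cationic divalent palladium hydride carrying the bulky diphosphine walks the double bond along the chain by reversible insertion and beta-hydride elimination and only the unhindered linear acyl palladium is alcoholysed at a useful rate (Curtin–Hammett selection), so either chain end gives the same n-octacosanoyl ester with every atom of 5, CO and 6 retained and no stereocentre formed.

**Compound list**
1 | 1-bromotridecane | CCCCCCCCCCCCCBr | starting material
2 | tridecyl(triphenyl)phosphonium bromide | CCCCCCCCCCCCC[P+](c1ccccc1)(c1ccccc1)c1ccccc1.[Br-] | intermediate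
3 | tetradecanal | CCCCCCCCCCCCCC=O | starting material
4 | tridecylidene(triphenyl)phosphorane | CCCCCCCCCCCCC=P(c1ccccc1)(c1ccccc1)c1ccccc1 | intermediate
5 | (Z)-heptacos-13-ene | CCCCCCCCCCCC/C=C\CCCCCCCCCCCCC | intermediate
6 | 2-phenylethanol | OCCc1ccccc1 | starting material
7 | 2-phenylethyl octacosanoate (phenylethyl n-octacosanoate) | CCCCCCCCCCCCCCCCCCCCCCCCCCCC(=O)OCCc1ccccc1 | target

**Total step count:** 3
**Longest linear sequence:** 3 (1 → 2 → 5 → 7)

**Steps most likely to fail, with fallbacks**

Step 3 (highest risk). 2-Phenylethanol attacks the acyl palladium more slowly than methanol does, which can lower both the rate and the linear-to-branched ratio. The acid co-catalyst may also consume some of 6 by ether formation. The fallback sets out from 5 and comes back at 7. Alkene 5 is carbonylated with the same Pd(OAc)2/diphosphine/MeSO3H system under CO (20 bar) at 90 °C, but in methanol as nucleophile and solvent, the best-precedented form of this reaction. This gives methyl octacosanoate F1, which is crystallised free of branched isomers. The methoxy group of F1 is then exchanged for the phenylethoxy group by heating with 6 (3 equiv) and Ti(OiPr)4 (5 mol %) in toluene at 110 °C while methanol is distilled off, giving 7.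

Step 2. The basic ylide can enolise tetradecanal and cause aldol self-condensation, and a long-chain ylide may be poorly soluble and sluggish at low temperature. The fallback sets out from 1 and comes back at 5, using no carbonyl or phosphorus chemistry. Commercial tetradec-1-yne (C#CCCCCCCCCCCCC) is deprotonated with n-BuLi in THF at −78 °C to give lithium tetradec-1-ynide F2. F2 is alkylated with bromide 1 in THF/DMPU (0 °C to 50 °C) to give heptacos-13-yne F3. Semi-hydrogenation of F3 (H2 1 atm, Pd/CaCO3 poisoned with Pb(OAc)2, quinoline, hexane, rt) gives 5 as the pure Z isomer.

Step 1. The long-chain phosphonium salt may separate as a hygroscopic wax that resists crystallisation and drying, and residual water or PPh3 would then spoil the ylide chemistry. The fallback sets out from 1 (together with 3) and comes back at 5 without any phosphorus reagent. Bromide 1 is converted with Mg turnings in THF into tridecylmagnesium bromide F4. F4 is added to aldehyde 3 (0 °C to rt, 1 M HCl work-up) to give the symmetrical secondary alcohol heptacosan-14-ol F5. F5 is dehydrated by syn-elimination with Burgess reagent (methyl N-(triethylammoniosulfonyl)carbamate, toluene, 80 °C). Because F5 is symmetrical, elimination can only give heptacos-13-ene. It is obtained as a mixture of 5 and its geometric isomer (E)-heptacos-13-ene F6, and the mixture goes into step 3 unchanged since both isomers converge on 7.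

**Further compounds**
F1 | step 3 | methyl octacosanoate | CCCCCCCCCCCCCCCCCCCCCCCCCCCC(=O)OC
F2 | step 2 | lithium tetradec-1-ynide | [Li]C#CCCCCCCCCCCCC
F3 | step 2 | heptacos-13-yne | CCCCCCCCCCCCC#CCCCCCCCCCCCCC
F4 | step 1 | tridecylmagnesium bromide | CCCCCCCCCCCCC[Mg]Br
F5 | step 1 | heptacosan-14-ol | CCCCCCCCCCCCCC(O)CCCCCCCCCCCCC
F6 | step 1 | (E)-heptacos-13-ene | CCCCCCCCCCCC/C=C/CCCCCCCCCCCCC
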